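The route is built on the C4–C4a disconnection of the flavonol. In the target the C4 carbonyl of ring C is bonded to C4a of ring A, the carbon lying between C8a (which carries O1) and the methoxy-bearing C5. An aryl anion generated at C4a from an iodide can therefore acylate an ester that O1 already holds on the C2=C3 enol ether. This closes ring C at the chromone oxidation level in one operation, with ring B and the C3 oxygen in place. The precursor is a tetrasubstituted β-aryloxy-α-benzyloxyacrylate (ester cis to the aryloxy group), assembled from a regiodefined iodophenol and a ring B enol triflate bearing the Roche-ester-derived side chain.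

Key step: step 13

Remark on the chemistry: the side-chain stereocentre is taken unchanged from the (R)-Roche ester; no bond to it is made or broken, and its descriptor becomes S only because the CIP priorities change when the ester carbon becomes a CH2 group.

Step 1
Reactants: 1 3-hydroxy-4,5-dimethoxybenzaldehyde
Product: 2 3,4-dimethoxy-5-[(triisopropylsilyl)oxy]benzaldehyde
Conditions: i-Pr3SiCl, imidazole, DMF, rt
Reagents that add atoms: triisopropylsilyl chloride, CC(C)[Si](Cl)(C(C)C)C(C)C
Why: Imidazole-promoted silylation of the phenol is routine, and the bulky triisopropylsilyl ether should withstand peracid, organolithium and dilute acid and later shields the neighbouring ring position.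

Step 2
Reactants: 2 3,4-dimethoxy-5-[(triisopropylsilyl)oxy]benzaldehyde
Product: 4 3,4-dimethoxy-5-[(triisopropylsilyl)oxy]phenol, via aryl formate 3 (not isolated)
Conditions: mCPBA, CH2Cl2, 0 °C to rt; aq. Na2S2O3/NaHCO3 wash; then Et3N, MeOH, rt
Reagents that add atoms: 3-chloroperoxybenzoic acid, OOC(=O)c1cccc(Cl)c1
Why: Baeyer–Villiger (Dakin-type) oxidation of the electron-rich benzaldehyde proceeds by aryl migration, helped by the para methoxy group, and the aryl formate is then methanolysed under mild amine catalysis that leaves the aryl silyl ether intact.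

Step 3
Reactants: 4 3,4-dimethoxy-5-[(triisopropylsilyl)oxy]phenol
Product: 5 [2,3-dimethoxy-5-(methoxymethoxy)phenoxy]triisopropylsilane
Conditions: MOMCl, i-Pr2NEt, CH2Cl2, 0 °C to rt
Reagents that add atoms: chloromethyl methyl ether, COCCl
Why: O-Alkylation of the phenol with chloromethyl methyl ether installs the methoxymethyl ether, a strong directing group for ortho-lithiation.

Step 4
Reactants: 5 [2,3-dimethoxy-5-(methoxymethoxy)phenoxy]triisopropylsilane
Product: 7 [4-iodo-2,3-dimethoxy-5-(methoxymethoxy)phenoxy]triisopropylsilane, via aryllithium 6 (not isolated)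
Conditions: n-BuLi, THF, 0 °C; then I2, –78 °C to rt
Reagents that add atoms: iodine, II
Why: Directed ortho-metalation should occur at the carbon flanked by the methoxymethoxy and methoxy groups, which both coordinate lithium, and not at the other ortho carbon next to the bulky, poorly coordinating silyl ether; iodine then traps the aryllithium.

Step 5
Reactants: 7 [4-iodo-2,3-dimethoxy-5-(methoxymethoxy)phenoxy]triisopropylsilane
Product: 8 2-iodo-3,4-dimethoxy-5-[(triisopropylsilyl)oxy]phenol
Conditions: conc. aq. HCl (cat.), MeOH, 40 °C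
Reagents that add atoms: none
Why: Acid-catalysed methanolysis cleaves the acetal-type methoxymethyl ether, while the hindered aryl triisopropylsilyl ether, the methyl ethers and the aryl iodide should persist.

Step 6
Reactants: 9 methyl (2R)-3-hydroxy-2-methylpropanoate (Roche ester)
Product: 10 methyl (2R)-3-(benzyloxy)-2-methylpropanoate
Conditions: BnOC(=NH)CCl3, TfOH (cat.), CH2Cl2/cyclohexane, 0 °C to rt
Reagents that add atoms: benzyl 2,2,2-trichloroacetimidate, N=C(OCc1ccccc1)C(Cl)(Cl)Cl
Why: Acid-catalysed benzylation with the trichloroacetimidate forms the ether without base, so the stereocentre alpha to the ester is neither epimerised nor lost by β-elimination.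

Step 7
Reactants: 10 methyl (2R)-3-(benzyloxy)-2-methylpropanoate
Product: 11 (2R)-3-(benzyloxy)-2-methylpropanal
Conditions: i-Bu2AlH, CH2Cl2, –78 °C; MeOH, then aq. KNaC4H4O6; crude product used at once
Reagents that add atoms: none
Why: Partial reduction of the ester with i-Bu2AlH at –78 °C stops at the aluminium hemiacetal, stabilised by chelation to the β-benzyloxy oxygen, and releases the aldehyde on work-up; immediate use protects its alpha stereocentre.

Step 8
Reactants: 11 (2R)-3-(benzyloxy)-2-methylpropanal
Product: 12 ({[(2S)-2-methylbut-3-en-1-yl]oxy}methyl)benzene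
Conditions: Ph3PCH3Br, KN(SiMe3)2, THF, 0 °C; then 11, –78 to 0 °C
Reagents that add atoms: methyltriphenylphosphonium bromide, C[P+](c1ccccc1)(c1ccccc1)c1ccccc1.[Br-]
Why: Wittig methylenation with the salt-free ylide at low temperature is faster than enolisation of the aldehyde, so the stereocentre is carried over unchanged.

Step 9
Reactants: 12 ({[(2S)-2-methylbut-3-en-1-yl]oxy}methyl)benzene; 13 methyl 3-bromo-4-methoxybenzoate
Product: 15 methyl 3-[(3S)-4-(benzyloxy)-3-methylbutyl]-4-methoxybenzoate, via B-alkyl-9-BBN 14 (not isolated)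
Conditions: 9-BBN, THF, 0 °C to rt; then 13, Pd(dppf)Cl2 (cat.), aq. K3PO4, DMF, 60 °C
Reagents that add atoms: none
Why: Anti-Markovnikov hydroboration of the terminal alkene with 9-BBN followed by B-alkyl Suzuki–Miyaura coupling with the aryl bromide forms the sp3–sp2 bond under conditions that tolerate the methyl ester and leave the stereocentre untouched.

Step 10
Reactants: 15 methyl 3-[(3S)-4-(benzyloxy)-3-methylbutyl]-4-methoxybenzoate; 16 methyl 2-(benzyloxy)acetate
Product: 18 methyl 2-(benzyloxy)-3-{3-[(3S)-4-(benzyloxy)-3-methylbutyl]-4-methoxyphenyl}-3-oxopropanoate, via lithium enolate 17 (not isolated)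
Conditions: 16, LiN(SiMe3)2 (excess), THF, –78 °C; then 15, –78 to 0 °C; aq. NH4Cl
Reagents that add atoms: none
Why: Crossed Claisen condensation in which the fully preformed glycolate enolate is acylated by the non-enolisable benzoate, while the excess amide base deprotonates the β-keto ester as it forms and so drives the condensation.

Step 11
Reactants: 18 methyl 2-(benzyloxy)-3-{3-[(3S)-4-(benzyloxy)-3-methylbutyl]-4-methoxyphenyl}-3-oxopropanoate
Product: 20 methyl (2E)-2-(benzyloxy)-3-{3-[(3S)-4-(benzyloxy)-3-methylbutyl]-4-methoxyphenyl}-3-{[(trifluoromethyl)sulfonyl]oxy}prop-2-enoate, via chelated sodium enolate 19 (not isolated)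
Conditions: NaH, CH2Cl2, 0 °C; then Tf2O, –78 to 0 °C
Reagents that add atoms: trifluoromethanesulfonic anhydride, O=S(=O)(OS(=O)(=O)C(F)(F)F)C(F)(F)F
Why: O-Sulfonylation of the sodium enolate, in which sodium bridges the enolate oxygen and the ester carbonyl, should place the triflate cis to the ester (stereoselective enol triflate formation from a β-keto ester).

Step 12
Reactants: 8 2-iodo-3,4-dimethoxy-5-[(triisopropylsilyl)oxy]phenol; 20 methyl (2E)-2-(benzyloxy)-3-{3-[(3S)-4-(benzyloxy)-3-methylbutyl]-4-methoxyphenyl}-3-{[(trifluoromethyl)sulfonyl]oxy}prop-2-enoate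
Product: 22 methyl (2E)-2-(benzyloxy)-3-{3-[(3S)-4-(benzyloxy)-3-methylbutyl]-4-methoxyphenyl}-3-{2-iodo-3,4-dimethoxy-5-[(triisopropylsilyl)oxy]phenoxy}prop-2-enoate, via caesium phenoxide 21 (not isolated)
Conditions: Cs2CO3, MeCN, 0 °C to rt
Reagents that add atoms: none
Why: Nucleophilic vinylic substitution by addition–elimination, in which the phenoxide adds to the ester-activated β-carbon and triflate leaves faster than the intermediate enolate rotates, should give the aryl enol ether with retention, that is with the ester cis to the aryloxy group.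

Step 13
Reactants: 22 methyl (2E)-2-(benzyloxy)-3-{3-[(3S)-4-(benzyloxy)-3-methylbutyl]-4-methoxyphenyl}-3-{2-iodo-3,4-dimethoxy-5-[(triisopropylsilyl)oxy]phenoxy}prop-2-enoate
Product: 24 3-(benzyloxy)-2-{3-[(3S)-4-(benzyloxy)-3-methylbutyl]-4-methoxyphenyl}-5,6-dimethoxy-7-[(triisopropylsilyl)oxy]-4H-chromen-4-one, via arylmagnesium chloride 23 (not isolated)
Conditions: i-PrMgCl·LiCl, THF, –40 to 0 °C; aq. NH4Cl
Reagents that add atoms: none
Why: Proposed new method: iodine–magnesium exchange at the C4a iodide, accelerated by the two flanking oxygen substituents (the O1 enol ether and the C5 methoxy group), should be faster at –40 °C than attack of the alkylmagnesium reagent on the donor-deactivated ester, and arylmagnesium 23 then adds to the ester carbonyl held cis to it on the enol ether and expels methoxide, forming C4–C4a. The closest known reaction is the Parham cyclisation, in which an aryl anion made by halogen–metal exchange acylates a tethered ester or amide to give chromanones and related benzo-fused ketones; the extension is to a β-aryloxyacrylate, which delivers the chromone directly. Ring C closes in a 6-exo-trig mode at the ester carbonyl. No stereocentre is formed, and the side-chain stereocentre is remote from every reacting site. The step needs exchange before carbonyl addition (secured by the iodide and the low temperature), a single acylation site on ring A (secured by the position of the iodine) and a cis relation of ester and aryloxy group (secured by the E geometry of 22). The new carbonyl is a vinylogous ester inside the pyranone and should resist a second addition.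

Step 14
Reactants: 24 3-(benzyloxy)-2-{3-[(3S)-4-(benzyloxy)-3-methylbutyl]-4-methoxyphenyl}-5,6-dimethoxy-7-[(triisopropylsilyl)oxy]-4H-chromen-4-one
Product: 25 3-(benzyloxy)-2-{3-[(3S)-4-(benzyloxy)-3-methylbutyl]-4-methoxyphenyl}-7-hydroxy-5,6-dimethoxy-4H-chromen-4-one
Conditions: Bu4NF, AcOH, THF, 0 °C
Reagents that add atoms: none
Why: Fluoride cleaves the aryl silyl ether readily because the C7 phenoxide, vinylogous to the C4 carbonyl, is a good leaving group from silicon, and acetic acid buffering protects the chromone from basic fluoride.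

Step 15
Reactants: 25 3-(benzyloxy)-2-{3-[(3S)-4-(benzyloxy)-3-methylbutyl]-4-methoxyphenyl}-7-hydroxy-5,6-dimethoxy-4H-chromen-4-one
Product: 26 3,7-dihydroxy-2-{3-[(3S)-4-hydroxy-3-methylbutyl]-4-methoxyphenyl}-5,6-dimethoxy-4H-chromen-4-one
Conditions: H2 (1 atm), 10% Pd/C, EtOAc/MeOH, rt
Reagents that add atoms: none
Why: Hydrogenolysis over Pd on carbon removes the O3 benzyl ether and the primary alkyl benzyl ether in one operation without reducing the aromatic pyranone or touching the stereocentre, which gives the target.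

Compound list

1 | 3-hydroxy-4,5-dimethoxybenzaldehyde | COc1cc(C=O)cc(O)c1OC | starting material
2 | 3,4-dimethoxy-5-[(triisopropylsilyl)oxy]benzaldehyde | COc1cc(C=O)cc(O[Si](C(C)C)(C(C)C)C(C)C)c1OC | intermediate
3 | 3,4-dimethoxy-5-[(triisopropylsilyl)oxy]phenyl formate | COc1cc(OC=O)cc(O[Si](C(C)C)(C(C)C)C(C)C)c1OC | intermediate (not isolated)
4 | 3,4-dimethoxy-5-[(triisopropylsilyl)oxy]phenol | COc1cc(O)cc(O[Si](C(C)C)(C(C)C)C(C)C)c1OC | intermediate
5 | [2,3-dimethoxy-5-(methoxymethoxy)phenoxy]triisopropylsilane | COCOc1cc(OC)c(OC)c(O[Si](C(C)C)(C(C)C)C(C)C)c1 | intermediate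
6 | {2,3-dimethoxy-6-(methoxymethoxy)-4-[(triisopropylsilyl)oxy]phenyl}lithium | COCOc1cc(O[Si](C(C)C)(C(C)C)C(C)C)c(OC)c(OC)c1[Li] | intermediate (not isolated)
7 | [4-iodo-2,3-dimethoxy-5-(methoxymethoxy)phenoxy]triisopropylsilane | COCOc1cc(O[Si](C(C)C)(C(C)C)C(C)C)c(OC)c(OC)c1I | intermediate
8 | 2-iodo-3,4-dimethoxy-5-[(triisopropylsilyl)oxy]phenol | Oc1cc(O[Si](C(C)C)(C(C)C)C(C)C)c(OC)c(OC)c1I | intermediate
9 | methyl (2R)-3-hydroxy-2-methylpropanoate (Roche ester) | COC(=O)[C@H](C)CO | starting material
10 | methyl (2R)-3-(benzyloxy)-2-methylpropanoate | COC(=O)[C@H](C)COCc1ccccc1 | intermediate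
11 | (2R)-3-(benzyloxy)-2-methylpropanal | O=C[C@H](C)COCc1ccccc1 | intermediate
12 | ({[(2S)-2-methylbut-3-en-1-yl]oxy}methyl)benzene | C=C[C@H](C)COCc1ccccc1 | intermediate
13 | methyl 3-bromo-4-methoxybenzoate | COC(=O)c1ccc(OC)c(Br)c1 | starting material
14 | 9-[(3S)-4-(benzyloxy)-3-methylbutyl]-9-borabicyclo[3.3.1]nonane | B1(CC[C@H](C)COCc2ccccc2)C2CCCC1CCC2 | intermediate (not isolated)
15 | methyl 3-[(3S)-4-(benzyloxy)-3-methylbutyl]-4-methoxybenzoate | COC(=O)c1ccc(OC)c(CC[C@H](C)COCc2ccccc2)c1 | intermediate
16 | methyl 2-(benzyloxy)acetate | COC(=O)COCc1ccccc1 | starting material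
17 | lithium 2-(benzyloxy)-1-methoxyethen-1-olate (enolate of 16) | [Li+].COC([O-])=COCc1ccccc1 | intermediate (not isolated)
18 | methyl 2-(benzyloxy)-3-{3-[(3S)-4-(benzyloxy)-3-methylbutyl]-4-methoxyphenyl}-3-oxopropanoate (C2 undefined, keto and enol forms) | COC(=O)C(OCc1ccccc1)C(=O)c1ccc(OC)c(CC[C@H](C)COCc2ccccc2)c1 | intermediate
19 | sodium enolate of 18 (enolate oxygen cis to the ester) | [Na+].COC(=O)/C(OCc1ccccc1)=C(\[O-])c1ccc(OC)c(CC[C@H](C)COCc2ccccc2)c1 | intermediate (not isolated)
20 | methyl (2E)-2-(benzyloxy)-3-{3-[(3S)-4-(benzyloxy)-3-methylbutyl]-4-methoxyphenyl}-3-{[(trifluoromethyl)sulfonyl]oxy}prop-2-enoate | COC(=O)/C(OCc1ccccc1)=C(\OS(=O)(=O)C(F)(F)F)c1ccc(OC)c(CC[C@H](C)COCc2ccccc2)c1 | intermediate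
21 | caesium 2-iodo-3,4-dimethoxy-5-[(triisopropylsilyl)oxy]phenolate | [Cs+].[O-]c1cc(O[Si](C(C)C)(C(C)C)C(C)C)c(OC)c(OC)c1I | intermediate (not isolated)
22 | methyl (2E)-2-(benzyloxy)-3-{3-[(3S)-4-(benzyloxy)-3-methylbutyl]-4-methoxyphenyl}-3-{2-iodo-3,4-dimethoxy-5-[(triisopropylsilyl)oxy]phenoxy}prop-2-enoate | COC(=O)/C(OCc1ccccc1)=C(\Oc1cc(O[Si](C(C)C)(C(C)C)C(C)C)c(OC)c(OC)c1I)c1ccc(OC)c(CC[C@H](C)COCc2ccccc2)c1 | intermediate
23 | arylmagnesium chloride derived from 22 (MgCl in place of I at C4a) | COC(=O)/C(OCc1ccccc1)=C(\Oc1cc(O[Si](C(C)C)(C(C)C)C(C)C)c(OC)c(OC)c1[Mg]Cl)c1ccc(OC)c(CC[C@H](C)COCc2ccccc2)c1 | intermediate (not isolated)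
24 | 3-(benzyloxy)-2-{3-[(3S)-4-(benzyloxy)-3-methylbutyl]-4-methoxyphenyl}-5,6-dimethoxy-7-[(triisopropylsilyl)oxy]-4H-chromen-4-one | COc1ccc(-c2oc3cc(O[Si](C(C)C)(C(C)C)C(C)C)c(OC)c(OC)c3c(=O)c2OCc2ccccc2)cc1CC[C@H](C)COCc1ccccc1 | intermediate
25 | 3-(benzyloxy)-2-{3-[(3S)-4-(benzyloxy)-3-methylbutyl]-4-methoxyphenyl}-7-hydroxy-5,6-dimethoxy-4H-chromen-4-one | COc1ccc(-c2oc3cc(O)c(OC)c(OC)c3c(=O)c2OCc2ccccc2)cc1CC[C@H](C)COCc1ccccc1 | intermediate
26 | 3,7-dihydroxy-2-{3-[(3S)-4-hydroxy-3-methylbutyl]-4-methoxyphenyl}-5,6-dimethoxy-4H-chromen-4-one | COc1ccc(-c2oc3cc(O)c(OC)c(OC)c3c(=O)c2O)cc1CC[C@H](C)CO | target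

Total step count: 15. Longest linear sequence: 10 steps (steps 6 to 15, from Roche ester 9); the ring A branch (steps 1 to 5) joins at step 12.

Steps most likely to fail

Step 13 (the labelled step). The iodine–magnesium exchange on the electron-rich ring may be slower than attack of the alkylmagnesium reagent on the acrylate, either at the ester or by conjugate addition with loss of the phenoxide, or the arylmagnesium may be protonated before it cyclises. The fallback uses known chemistry (Baker–Venkataraman route to 3-alkoxyflavones), sets out from 5 and 15 and returns at 24. Aryllithium 6, made from 5 as in step 4, would be acylated with 2-(benzyloxy)-N-methoxy-N-methylacetamide to give the benzyloxymethyl aryl ketone F1. HCl in MeOH would remove the methoxymethyl group to give the ortho-hydroxy ketone F2. Ester 15 would be saponified (LiOH, THF/MeOH/H2O) to the benzoic acid F3 and converted with (COCl)2 and catalytic DMF into the acid chloride F4. Treatment of F2 with excess LiN(SiMe3)2 (THF, –78 °C) and then F4 should give, by Baker–Venkataraman-type C-acylation of the ketone enolate, the 1,3-diketone F5. Acid-catalysed cyclodehydration (catalytic TsOH, toluene, gentle warming) should then close ring C through O1–C2 and give 24. The C4–C4a bond is made at the same lithiated carbon, so the ring A regiochemistry is unchanged.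

Step 12. The phenoxide may attack sulfur of the triflate, transferring the triflyl group to the phenol and returning the enolate of 18, instead of attacking the hindered, donor-substituted β-carbon; reversible phenoxide addition may also scramble the alkene geometry. The fallback sets out from 18 and returns at 22. Keto ester 18 would be converted with the Vilsmeier reagent ((COCl)2, DMF, CH2Cl2) into the β-chloroacrylate F6, the isomer with chlorine cis to the ester being separated if both form. Chloride offers no site for attack other than carbon, and its displacement by phenoxide 21 (8, Cs2CO3, DMF, gentle warming, optionally catalytic DABCO) should give 22.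

Step 10. Self-condensation of the glycolate enolate, or its decomposition on warming, may outpace acylation by the electron-rich and weakly electrophilic benzoate. The fallback sets out from 15 and returns at 18. Ester 15 would be converted directly into the Weinreb amide F7 (MeNH(OMe)·HCl, i-PrMgCl, THF, –20 °C). Amide F7 would then acylate lithium enolate 17 at –78 to 0 °C; the chelated tetrahedral adduct should persist until work-up, so the acylation does not depend on a Claisen equilibrium, and 18 should result.

Further compounds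

F1 | step 13 | 2-(benzyloxy)-1-{2,3-dimethoxy-6-(methoxymethoxy)-4-[(triisopropylsilyl)oxy]phenyl}ethan-1-one | COCOc1cc(O[Si](C(C)C)(C(C)C)C(C)C)c(OC)c(OC)c1C(=O)COCc1ccccc1
F2 | step 13 | 2-(benzyloxy)-1-{6-hydroxy-2,3-dimethoxy-4-[(triisopropylsilyl)oxy]phenyl}ethan-1-one | Oc1cc(O[Si](C(C)C)(C(C)C)C(C)C)c(OC)c(OC)c1C(=O)COCc1ccccc1
F3 | step 13 | 3-[(3S)-4-(benzyloxy)-3-methylbutyl]-4-methoxybenzoic acid | OC(=O)c1ccc(OC)c(CC[C@H](C)COCc2ccccc2)c1
F4 | step 13 | 3-[(3S)-4-(benzyloxy)-3-methylbutyl]-4-methoxybenzoyl chloride | ClC(=O)c1ccc(OC)c(CC[C@H](C)COCc2ccccc2)c1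
F5 | step 13 | 2-(benzyloxy)-1-{3-[(3S)-4-(benzyloxy)-3-methylbutyl]-4-methoxyphenyl}-3-{6-hydroxy-2,3-dimethoxy-4-[(triisopropylsilyl)oxy]phenyl}propane-1,3-dione | Oc1cc(O[Si](C(C)C)(C(C)C)C(C)C)c(OC)c(OC)c1C(=O)C(OCc1ccccc1)C(=O)c1ccc(OC)c(CC[C@H](C)COCc2ccccc2)c1
F6 | step 12 | methyl (2E)-2-(benzyloxy)-3-chloro-3-{3-[(3S)-4-(benzyloxy)-3-methylbutyl]-4-methoxyphenyl}prop-2-enoate | COC(=O)/C(OCc1ccccc1)=C(\Cl)c1ccc(OC)c(CC[C@H](C)COCc2ccccc2)c1
F7 | step 10 | 3-[(3S)-4-(benzyloxy)-3-methylbutyl]-N,4-dimethoxy-N-methylbenzamide | CON(C)C(=O)c1ccc(OC)c(CC[C@H](C)COCc2ccccc2)c1
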